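The ratio I start from is incoming ligand the gas can offer during the run over starting complex charged.

the same everywhere: gas 200 mM (held); time 50 min
- south: starting complex 1.5 M
- south-east: starting complex 2.0 M
- east: starting complex 3.0 M

    starting complex + incoming ligand ⇌ leaving ligand + complex with one exchanged (K1 = 20, k1 = 0.014 M⁻¹ s⁻¹)
    complex with one exchanged + incoming ligand ⇌ leaving ligand + complex with two exchanged (K2 = 8.6, k2 = 0.094 M⁻¹ s⁻¹)
    complex with two exchanged + incoming ligand ⇌ leaving ligand + complex with three exchanged (K3 = 200, k3 = 0.0026 M⁻¹ s⁻¹)
    starting complex + complex with two exchanged → side product (k4 = 3.9 × 10⁻⁴ M⁻¹ s⁻¹)
    gas ⇌ incoming ligand, rate k5*(csat - [incoming ligand]) (k5 = 0.0050 s⁻¹, csat = 200 mM)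

- in percentages every species weighs as the starting complex in it: one side product counts as two
- at the start none of incoming ligand is dissolved
- "hardly changes" means that all values lie within two and a half points (for a concentration: within two and a half percent of the largest)
- run time (south): 50 min

- [complex with two exchanged] at the end for south, south-east, east, in this order
- the course of these numbers from the first flask to the last (falls, then rises / hardly changes / rises all the way / falls all the way / rises, then falls)

For south the supply number is 2.00: the transfer coefficient times the saturation concentration times the run time, divided by the charge, which is the exchanges per starting complex the gas could pay for if dissolved ligand stayed at zero. For east it falls to 1.00, yet the offer in concentration is 3.00 M in both.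

Now I go round once more and put the first answer back, with dissolved ligand above zero. The first exchange alone, forward and at the charged concentrations, gives incoming ligand a half-life of 0.55 min, shorter than the 2.31 min of the transfer, so the transfer is the rate-limiting step at the start of south. Balancing the two there puts dissolved ligand near 0.0385 M. Holding that same balance through the run, with starting complex kept as charged, is a rough estimate that lowers the supply number to 1.62 for south and 0.894 for east.

I read this as follows: by this estimate south can pay for more than one exchange per complex and east for fewer, so I expect the twice-exchanged share to fall as the charge rises, while the concentration is share times charge. These pull against each other, so I commit to a shallow row. One number isn't enough for a value, though. It holds neither the way back nor the side product, and in south the twice-exchanged complex has a half-life of 20 min by the side reaction alone, with starting complex as charged, shorter than the run. My reckoning therefore gives no concentration.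

The forecast does: 0.28 M, 0.3 M and 0.28 M, with a course that rises, then falls, on the words “I expect a shallow maximum”.

The simulation gives 0.296 M, 0.304 M and 0.279 M, a course that rises, then falls. The row turns at a charge of 1.9 M. At 50.0 min the south flask holds 1.16 leaving ligand per starting complex charged, which is 58.0 % of its supply number. The east flask holds 0.743, which is 74.3 % of its 1.00.

All constants belong to no real substance, and the outcome is calculated.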